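**Retrosynthetic overview**

1. The route rests on the homoallylic alcohol array O–C2(H)–C1(H)–C15(=C17H2), shared by the 14-membered carbocycle (C1–C14) and the cis-fused five-membered lactone ring (O–C2–C1–C15–C16). This is the product pattern of a [2,3]-Wittig shift, and with C3≡C4 as an alkyne the carbanion carbon C2 is propargylic.
2. Key disconnection C1–C2: the carbocycle comes from the 17-membered ether C2–O–C17H2–C15(CH2OTBS)=C1H–C14, whose in-ring alkene has C14 cis to C17. Ring contraction sets C1 and C2 together.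
3. The ether comes from a seco hydroxy chloride by Williamson closure. Its C1=C15 geometry is fixed beforehand by a temporary six-membered lactone (Brown allylation, acylation, ring-closing metathesis, reduction). C2–C13 come from nerol, 1-(trimethylsilyl)propyne and formaldehyde.
4. After the contraction: C3≡C4 to the E C4-methyl alkene (hydroalumination–iodination, Me2CuLi), oxidative γ-lactonisation, C13–OH-directed epoxidation, inversion at C13 with acetate.
5. Ring order: six-membered template lactone (opened again), 17-membered ether, 14-membered carbocycle, γ-lactone, epoxide.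

Key step: step 16

Remark on the chemistry (cembrane numbering throughout): the epoxide oxygen of the target is threo to the C13 oxygen, whereas hydroxyl-directed epoxidation of a 2-methyl allylic alcohol gives the erythro epoxy alcohol; C13 is therefore carried as its 13S epimer, which directs oxygen to the required face, and is inverted with acetate in the last step.

**Route**

Step 1
Reactants: 1 nerol
Product: 2 neryl bromide
Conditions: PBr3 (0.4 equiv), Et2O, −10 °C
Reagents that add atoms: phosphorus tribromide, BrP(Br)Br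
Why: Alcohol-to-bromide substitution with PBr3 runs by SN2 on the bromophosphite, and at low temperature neither allylic transposition nor Z-to-E isomerisation should intervene.

Step 2
Reactants: 2 neryl bromide; 3 1-(trimethylsilyl)propyne
Product: 5 trimethyl[(5Z)-6,10-dimethylundeca-5,9-dien-1-yn-1-yl]silane, via 3-(trimethylsilyl)propargyllithium 4 (not isolated)
Conditions: 3, n-BuLi, THF, −78 → −20 °C; then 2, −78 → 0 °C
Reagents that add atoms: none
Why: Propargylic lithiation of 3 gives 4, whose silyl cap directs alkylation to the propargylic carbon, and SN2 alkylation of the primary allylic bromide forms C5–C6 with the 7Z alkene untouched (propargylation of an allylic halide).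

Step 3
Reactants: 5 silyl enyne
Product: 6 (2E,6Z)-2,6-dimethyl-11-(trimethylsilyl)undeca-2,6-dien-10-yn-1-ol
Conditions: SeO2 (0.3 equiv), t-BuOOH, salicylic acid (cat.), CH2Cl2, rt
Reagents that add atoms: selenium dioxide (oxygen carrier), O=[Se]=O; tert-butyl hydroperoxide (terminal oxygen source), CC(C)(C)OO
Why: Selenium dioxide allylic oxidation (ene reaction, then [2,3]-sigmatropic shift) attacks the E methyl group of the terminal isopropylidene unit, which is more accessible than the internal 7Z alkene, and should give the E allylic alcohol that becomes C13.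

Step 4
Reactants: 6 allylic alcohol
Product: 7 (2E,6Z)-2,6-dimethyl-11-(trimethylsilyl)undeca-2,6-dien-10-ynal
Conditions: MnO2 (excess), CH2Cl2, rt
Reagents that add atoms: none
Why: MnO2 oxidises only the allylic alcohol (heterogeneous allylic oxidation) and leaves the silylalkyne and both alkenes alone, so the 11E enal should form without isomerisation.

Step 5
Reactants: 7 enal
Product: 9 (4S,5E,9Z)-5,9-dimethyl-14-(trimethylsilyl)tetradeca-1,5,9-trien-13-yn-4-ol, via diisopinocampheylborinate 8 (not isolated)
Conditions: Ipc2B(allyl) (the enantiomer that gives 13S; from α-pinene, commercial pentane solution), Et2O, −100 → −78 °C; then HOCH2CH2NH2, 0 °C → rt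
Reagents that add atoms: B-allyldiisopinocampheylborane, C=CCB(C1CC2CC(C1C)C2(C)C)C1CC2CC(C1C)C2(C)C
Why: Brown asymmetric allylboration goes through a chair transition state in which the isopinocampheyl groups of the chosen enantiomer direct allyl to the si face of the α-methyl enal, which sets C13 as S; the ethanolamine work-up releases 9 from borinate 8 without the hydroxide that would cleave the alkynylsilane.

Step 6
Reactants: 10 ethyl 2-(hydroxymethyl)acrylate
Product: 11 ethyl 2-{[(tert-butyldimethylsilyl)oxy]methyl}acrylate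
Conditions: TBSCl, imidazole, CH2Cl2, 0 °C → rt
Reagents that add atoms: tert-butyldimethylsilyl chloride, CC(C)(C)[Si](C)(C)Cl
Why: Standard silylation of a primary alcohol with TBSCl and imidazole.

Step 7
Reactants: 11 silyloxymethyl acrylate
Product: 13 2-{[(tert-butyldimethylsilyl)oxy]methyl}acrylic acid, via lithium carboxylate 12 (not isolated)
Conditions: LiOH, THF/H2O, 0 °C → rt; then 1 M HCl to pH 4, 0 °C
Reagents that add atoms: lithium hydroxide, [Li+].[OH-]
Why: Saponification of the ethyl ester; the primary silyl ether should survive the base and the brief cold acidification.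

Step 8
Reactants: 9 homoallylic alcohol; 13 acrylic acid
Product: 14 (4S,5E,9Z)-5,9-dimethyl-14-(trimethylsilyl)tetradeca-1,5,9-trien-13-yn-4-yl 2-{[(tert-butyldimethylsilyl)oxy]methyl}acrylate
Conditions: DCC, DMAP (cat.), CH2Cl2, 0 °C → rt
Reagents that add atoms: none
Why: Steglich esterification of the hindered secondary allylic alcohol with DMAP as acyl-transfer catalyst; C13 is not touched.

Step 9
Reactants: 14 diene ester
Product: 15 (6S)-3-{[(tert-butyldimethylsilyl)oxy]methyl}-6-[(2E,6Z)-6-methyl-11-(trimethylsilyl)undeca-2,6-dien-10-yn-2-yl]-5,6-dihydro-2H-pyran-2-one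
Conditions: second-generation Grubbs catalyst RuCl2(=CHPh)(H2IMes)(PCy3) (5 mol %), CH2Cl2 (5 mM), 40 °C
Reagents that add atoms: none
Why: Ring-closing metathesis between the monosubstituted alkene and the acrylate closes the six-membered unsaturated lactone and releases ethene; the ring forces C14 and C17 to be cis on the new C1=C15 alkene, and the trisubstituted alkenes and the silyl-capped alkyne should not engage the catalyst.

Step 10
Reactants: 15 template lactone
Product: 16 (2E,5S,6E,10Z)-2-{[(tert-butyldimethylsilyl)oxy]methyl}-6,10-dimethyl-15-(trimethylsilyl)pentadeca-2,6,10-trien-14-yne-1,5-diol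
Conditions: i-Bu2AlH (4 equiv), CH2Cl2, −78 → 0 °C; aq. potassium sodium tartrate
Reagents that add atoms: none
Why: i-Bu2AlH reduces the unsaturated lactone in the 1,2-sense through the lactol to the ene-1,5-diol, so the cis relationship of C14 and C17 set by the ring is carried into the open chain; the aluminium alkoxide at low temperature should not induce silyl migration from O16.

Step 11
Reactants: 16 diol
Product: 18 (2Z,5S,6E,10Z)-1-chloro-2-{[(tert-butyldimethylsilyl)oxy]methyl}-6,10-dimethyl-15-(trimethylsilyl)pentadeca-2,6,10-trien-14-yn-5-ol, via primary mesylate 17 (not isolated)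
Conditions: MsCl (1.1 equiv), 2,4,6-collidine, LiCl, DMF, 0 °C
Reagents that add atoms: lithium chloride, [Li+].[Cl-]
Why: Collington–Meyers chlorination: the primary allylic hydroxyl is mesylated selectively over the hindered secondary C13–OH, and chloride displaces mesylate 17 by SN2 without allylic shift or loss of alkene geometry.

Step 12
Reactants: 18 hydroxy chloride
Product: 19 13-O-triisopropylsilyl ether of 18
Conditions: TIPSOTf, 2,6-lutidine, CH2Cl2, −78 → 0 °C
Reagents that add atoms: triisopropylsilyl trifluoromethanesulfonate, CC(C)[Si](C(C)C)(C(C)C)OS(=O)(=O)C(F)(F)F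
Why: Silylation of the hindered secondary allylic alcohol with the silyl triflate, done at once so that the C13 hydroxyl cannot close a dihydropyran onto the allylic chloride.

Step 13
Reactants: 19 C-silyl alkyne
Product: 20 terminal alkyne (19 without the alkynyl SiMe3 group)
Conditions: K2CO3 (0.5 equiv), MeOH, 0 °C → rt
Reagents that add atoms: none
Why: Methanolysis of the alkynyl C–Si bond under mild carbonate catalysis; the O-silyl ethers are stable and the small methoxide concentration should not displace the allylic chloride.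

Step 14
Reactants: 20 terminal alkyne
Product: 22 (6Z,10E,12S,14Z)-16-chloro-15-{[(tert-butyldimethylsilyl)oxy]methyl}-7,11-dimethyl-12-[(triisopropylsilyl)oxy]hexadeca-6,10,14-trien-2-yn-1-ol, via lithium acetylide 21 (not isolated)
Conditions: n-BuLi (1.05 equiv), THF, −78 °C; (CH2O)n, −78 → 20 °C; H2O
Reagents that add atoms: paraformaldehyde (as formaldehyde), C=O
Why: Deprotonation of the terminal alkyne at −78 °C is far faster than any attack of n-BuLi on the allylic chloride, and acetylide 21 adds to formaldehyde to install C2 as the propargylic alcohol; lithium acetylides and alkoxides do not alkylate allylic chlorides in THF at these temperatures.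

Step 15
Reactants: 22 seco hydroxy chloride
Product: 24 (7Z,11E,13S,15E)-16-{[(tert-butyldimethylsilyl)oxy]methyl}-8,12-dimethyl-13-[(triisopropylsilyl)oxy]-1-oxacycloheptadeca-7,11,15-trien-3-yne (ring carbons C14 and C17 cis on the 15-ene), via sodium alkoxide 23 (not isolated)
Conditions: NaH, THF/DMPU (10:1), 45 °C, syringe-pump addition of 22 (final 2 mM)
Reagents that add atoms: none
Why: Intramolecular Williamson etherification: the sodium propargylic alkoxide 23 displaces the primary allylic chloride by SN2 under high dilution and closes the 17-membered ring; the alkoxide is remote from the O16 silyl ether, so silyl migration cannot exchange the two CH2O groups on C15.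

Step 16
Reactants: 24 17-membered allyl propargyl ether
Product: 26 (1S,2R,13S)-16-(tert-butyldimethylsilyloxy)-13-(triisopropylsilyloxy)-18-norcembra-7Z,11E,15(17)-trien-3-yn-2-ol, via C2-lithiated ether 25 (not isolated)
Conditions: C2-symmetric bis(1-phenylethyl)amine (whichever enantiomer leads to the 1S,2R alcohol), n-BuLi → lithium bis(1-phenylethyl)amide (4 equiv), THF, −78 → −20 °C; H2O
Reagents that add atoms: none
Why: The chiral lithium amide removes one of the diastereotopic propargylic protons at C2 (the most acidic C–H, flanked by oxygen and the alkyne), and the α-oxy carbanion 25 attacks C1 through a five-membered envelope transition state while O–C17 breaks and C15=C17 becomes the exocyclic methylene; this is a [2,3]-Wittig sigmatropic rearrangement, the known ring contraction of macrocyclic allyl propargyl ethers to 14-membered propargylic alcohols. The 14-membered ring closes by sigmatropic contraction of the 17-membered ether (C1–C2 formed, O–C17 cleaved, the atoms O, C17 and C15 leave the ring), not by an end-to-end cyclisation, so no high dilution is needed. The syn C1/C2 relationship (H1 and H2 cis, as the cis-fused lactone requires) is controlled by the in-ring geometry of the C1=C15 alkene (C14 cis to C17, fixed in step 9) with the alkynyl group exo in the envelope. The absolute sense at C1 and C2 is controlled by the configuration of the amide base, which selects the C2 proton, acting together with the C13 silyloxy stereocentre that biases the ring conformation; a calibration run settles which base antipode is the matched one. The step needs deprotonation at C2 rather than at the allylic C17–H2 and a [2,3]- rather than a [1,2]-shift, and the propargylic acidity and the low temperature should secure both.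

Step 17
Reactants: 26 propargylic alcohol
Product: 28 (1S,2R,3Z,13S)-4-iodo-16-(tert-butyldimethylsilyloxy)-13-(triisopropylsilyloxy)-18-norcembra-3,7Z,11E,15(17)-tetraen-2-ol, via cyclic vinylaluminate 27 (not isolated)
Conditions: NaAlH2(OCH2CH2OMe)2 (Red-Al), THF, 0 °C → rt; EtOAc at −78 °C (destroys excess hydride); then I2, THF, −78 → 0 °C
Reagents that add atoms: iodine, II
Why: Hydroxyl-directed trans-hydroalumination of the propargylic alcohol: the alkoxyaluminium hydride delivers hydride to C3 and aluminium to C4 within the five-membered vinylaluminate 27, and iodinolysis with retention gives the vinyl iodide with C2 and iodine cis (Corey-type hydroalumination–iodination).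

Step 18
Reactants: 28 vinyl iodide
Product: 29 (1S,2S,13S)-16-(tert-butyldimethylsilyloxy)-13-(triisopropylsilyloxy)cembra-3E,7Z,11E,15(17)-tetraen-2-ol
Conditions: Me2CuLi (5 equiv, from MeLi and CuI), Et2O, −20 → 0 °C
Reagents that add atoms: lithium dimethylcuprate, [Li+].C[Cu-]C
Why: Me2CuLi replaces the vinylic iodide by methyl with retention of configuration (Corey–Posner coupling), which gives the 3E trisubstituted alkene; the alkoxide formed from the C2 hydroxyl is inert.

Step 19
Reactants: 29 bis-silyl ether
Product: 30 (1S,2S,13S)-13-(triisopropylsilyloxy)cembra-3E,7Z,11E,15(17)-tetraene-2,16-diol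
Conditions: PPTS (cat.), MeOH, rt
Reagents that add atoms: none
Why: Acid-catalysed methanolysis removes the primary TBS ether far faster than the secondary TIPS ether, and PPTS is too weak an acid to ionise the C2 allylic alcohol.

Step 20
Reactants: 30 2,16-diol
Product: 33 (1S,2S,13S)-13-(triisopropylsilyloxy)cembra-3E,7Z,11E,15(17)-tetraen-16,2-olide, via hydroxy enal 31 (not isolated), via lactol 32 (not isolated)
Conditions: TEMPO (0.2 equiv), PhI(OAc)2 (2.5 equiv), CH2Cl2, rt
Reagents that add atoms: none
Why: TEMPO/PhI(OAc)2 oxidises the primary allylic alcohol selectively to enal 31, the cis C2 hydroxyl closes lactol 32, and a second oxidation gives the α-methylene-γ-lactone (oxidative lactonisation of a 1,4-diol); the secondary C2 alcohol is oxidised much more slowly than it cyclises.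

Step 21
Reactants: 33 silyl ether lactone
Product: 34 (1S,2S,13S)-13-hydroxycembra-3E,7Z,11E,15(17)-tetraen-16,2-olide
Conditions: HF·pyridine, pyridine, THF, 0 °C → rt
Reagents that add atoms: none
Why: Fluoride-mediated cleavage of the secondary TIPS ether with pyridine-buffered HF, conditions under which the α-methylene lactone is not attacked by base.

Step 22
Reactants: 34 allylic alcohol
Product: 35 (1S,2S,11S,12S,13S)-11,12-epoxy-13-hydroxycembra-3E,7Z,15(17)-trien-16,2-olide
Conditions: VO(acac)2 (5 mol %), t-BuOOH (1.5 equiv, decane solution), CH2Cl2, 0 °C → rt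
Reagents that add atoms: tert-butyl hydroperoxide, CC(C)(C)OO
Why: VO(acac)2-catalysed, hydroxyl-directed epoxidation touches only the alkene of the allylic alcohol; with the O–C13–C12=C11 dihedral angle near 45° and H13 eclipsing the C12 methyl group (A1,2 strain control), the ring bond C13–C14 lies on the far face and oxygen is delivered to the erythro face, which sets C11 and C12 as in the target.

Step 23
Reactants: 35 epoxy alcohol
Product: 36 (1S,2S,3E,7Z,11S,12R,13R)-13-acetoxy-11,12-epoxycembra-3,7,15(17)-trien-16,2-olide (CNP0146076.3)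
Conditions: PPh3, DIAD, AcOH, toluene, 0 °C → rt
Reagents that add atoms: acetic acid, CC(=O)O
Why: Mitsunobu reaction: the C13 hydroxyl is activated as the alkoxyphosphonium ion and displaced by acetate with inversion (SN2), which turns 13S into the 13R acetate under neutral conditions that spare the epoxide and the α-methylene lactone.

**Compound list**

1 | nerol, (2Z)-3,7-dimethylocta-2,6-dien-1-ol | CC(C)=CCC/C(C)=C\CO | starting material
2 | neryl bromide, (2Z)-1-bromo-3,7-dimethylocta-2,6-diene | CC(C)=CCC/C(C)=C\CBr | intermediate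
3 | 1-(trimethylsilyl)propyne | CC#C[Si](C)(C)C | starting material
4 | 3-(trimethylsilyl)prop-2-yn-1-yllithium (formed in the flask) | [Li]CC#C[Si](C)(C)C | intermediate
5 | trimethyl[(5Z)-6,10-dimethylundeca-5,9-dien-1-yn-1-yl]silane | C[Si](C)(C)C#CCC/C=C(/C)CCC=C(C)C | intermediate
6 | (2E,6Z)-2,6-dimethyl-11-(trimethylsilyl)undeca-2,6-dien-10-yn-1-ol | C[Si](C)(C)C#CCC/C=C(/C)CC/C=C(\C)CO | intermediate
7 | (2E,6Z)-2,6-dimethyl-11-(trimethylsilyl)undeca-2,6-dien-10-ynal | C[Si](C)(C)C#CCC/C=C(/C)CC/C=C(\C)C=O | intermediate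
8 | diisopinocampheylborinate ester of 9 (formed in the flask; the SMILES here and in step 5 omit the stereocentres of the isopinocampheyl groups) | C[Si](C)(C)C#CCC/C=C(/C)CC/C=C(\C)[C@@H](OB(C1CC2CC(C1C)C2(C)C)C1CC2CC(C1C)C2(C)C)CC=C | intermediate
9 | (4S,5E,9Z)-5,9-dimethyl-14-(trimethylsilyl)tetradeca-1,5,9-trien-13-yn-4-ol | C[Si](C)(C)C#CCC/C=C(/C)CC/C=C(\C)[C@@H](O)CC=C | intermediate
10 | ethyl 2-(hydroxymethyl)acrylate | C=C(CO)C(=O)OCC | starting material
11 | ethyl 2-{[(tert-butyldimethylsilyl)oxy]methyl}acrylate | C=C(CO[Si](C)(C)C(C)(C)C)C(=O)OCC | intermediate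
12 | lithium 2-{[(tert-butyldimethylsilyl)oxy]methyl}acrylate (formed in the flask) | C=C(CO[Si](C)(C)C(C)(C)C)C(=O)[O-].[Li+] | intermediate
13 | 2-{[(tert-butyldimethylsilyl)oxy]methyl}acrylic acid | C=C(CO[Si](C)(C)C(C)(C)C)C(=O)O | intermediate
14 | (4S,5E,9Z)-5,9-dimethyl-14-(trimethylsilyl)tetradeca-1,5,9-trien-13-yn-4-yl 2-{[(tert-butyldimethylsilyl)oxy]methyl}acrylate | C[Si](C)(C)C#CCC/C=C(/C)CC/C=C(\C)[C@@H](OC(=O)C(=C)CO[Si](C)(C)C(C)(C)C)CC=C | intermediate
15 | (6S)-3-{[(tert-butyldimethylsilyl)oxy]methyl}-6-[(2E,6Z)-6-methyl-11-(trimethylsilyl)undeca-2,6-dien-10-yn-2-yl]-5,6-dihydro-2H-pyran-2-one | C[Si](C)(C)C#CCC/C=C(/C)CC/C=C(\C)[C@@H]1CC=C(CO[Si](C)(C)C(C)(C)C)C(=O)O1 | intermediate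
16 | (2E,5S,6E,10Z)-2-{[(tert-butyldimethylsilyl)oxy]methyl}-6,10-dimethyl-15-(trimethylsilyl)pentadeca-2,6,10-trien-14-yne-1,5-diol | C[Si](C)(C)C#CCC/C=C(/C)CC/C=C(\C)[C@@H](O)C/C=C(/CO[Si](C)(C)C(C)(C)C)CO | intermediate
17 | 1-O-methanesulfonate of 16 (formed in the flask) | C[Si](C)(C)C#CCC/C=C(/C)CC/C=C(\C)[C@@H](O)C/C=C(/CO[Si](C)(C)C(C)(C)C)COS(C)(=O)=O | intermediate
18 | (2Z,5S,6E,10Z)-1-chloro-2-{[(tert-butyldimethylsilyl)oxy]methyl}-6,10-dimethyl-15-(trimethylsilyl)pentadeca-2,6,10-trien-14-yn-5-ol | C[Si](C)(C)C#CCC/C=C(/C)CC/C=C(\C)[C@@H](O)C/C=C(/CO[Si](C)(C)C(C)(C)C)CCl | intermediate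
19 | 13-O-triisopropylsilyl ether of 18 | C[Si](C)(C)C#CCC/C=C(/C)CC/C=C(\C)[C@@H](O[Si](C(C)C)(C(C)C)C(C)C)C/C=C(/CO[Si](C)(C)C(C)(C)C)CCl | intermediate
20 | terminal alkyne, 19 without the alkynyl trimethylsilyl group | C#CCC/C=C(/C)CC/C=C(\C)[C@@H](O[Si](C(C)C)(C(C)C)C(C)C)C/C=C(/CO[Si](C)(C)C(C)(C)C)CCl | intermediate
21 | lithium acetylide of 20 (formed in the flask) | [Li]C#CCC/C=C(/C)CC/C=C(\C)[C@@H](O[Si](C(C)C)(C(C)C)C(C)C)C/C=C(/CO[Si](C)(C)C(C)(C)C)CCl | intermediate
22 | (6Z,10E,12S,14Z)-16-chloro-15-{[(tert-butyldimethylsilyl)oxy]methyl}-7,11-dimethyl-12-[(triisopropylsilyl)oxy]hexadeca-6,10,14-trien-2-yn-1-ol | OCC#CCC/C=C(/C)CC/C=C(\C)[C@@H](O[Si](C(C)C)(C(C)C)C(C)C)C/C=C(/CO[Si](C)(C)C(C)(C)C)CCl | intermediate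
23 | sodium alkoxide of 22 (formed in the flask) | [Na+].[O-]CC#CCC/C=C(/C)CC/C=C(\C)[C@@H](O[Si](C(C)C)(C(C)C)C(C)C)C/C=C(/CO[Si](C)(C)C(C)(C)C)CCl | intermediate
24 | (7Z,11E,13S,15E)-16-{[(tert-butyldimethylsilyl)oxy]methyl}-8,12-dimethyl-13-[(triisopropylsilyl)oxy]-1-oxacycloheptadeca-7,11,15-trien-3-yne | O1CC#CCC/C=C(/C)CC/C=C(\C)[C@@H](O[Si](C(C)C)(C(C)C)C(C)C)C/C=C(/CO[Si](C)(C)C(C)(C)C)C1 | intermediate
25 | 2-lithio derivative of 24 (formed in the flask) | O1C([Li])C#CCC/C=C(/C)CC/C=C(\C)[C@@H](O[Si](C(C)C)(C(C)C)C(C)C)C/C=C(/CO[Si](C)(C)C(C)(C)C)C1 | intermediate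
26 | (1S,2R,13S)-16-(tert-butyldimethylsilyloxy)-13-(triisopropylsilyloxy)-18-norcembra-7Z,11E,15(17)-trien-3-yn-2-ol | O[C@H]1C#CCC/C=C(/C)CC/C=C(\C)[C@@H](O[Si](C(C)C)(C(C)C)C(C)C)C[C@H]1C(=C)CO[Si](C)(C)C(C)(C)C | intermediate
27 | sodium cyclic vinylaluminate of 26, O2 and C4 on aluminium (formed in the flask) | [Na+].COCCO[Al-]1(OCCOC)O[C@H]2/C=C\1CC/C=C(/C)CC/C=C(\C)[C@@H](O[Si](C(C)C)(C(C)C)C(C)C)C[C@H]2C(=C)CO[Si](C)(C)C(C)(C)C | intermediate
28 | (1S,2R,3Z,13S)-4-iodo-16-(tert-butyldimethylsilyloxy)-13-(triisopropylsilyloxy)-18-norcembra-3,7Z,11E,15(17)-tetraen-2-ol | O[C@H]1/C=C(\I)CC/C=C(/C)CC/C=C(\C)[C@@H](O[Si](C(C)C)(C(C)C)C(C)C)C[C@H]1C(=C)CO[Si](C)(C)C(C)(C)C | intermediate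
29 | (1S,2S,13S)-16-(tert-butyldimethylsilyloxy)-13-(triisopropylsilyloxy)cembra-3E,7Z,11E,15(17)-tetraen-2-ol | O[C@H]1/C=C(\C)CC/C=C(/C)CC/C=C(\C)[C@@H](O[Si](C(C)C)(C(C)C)C(C)C)C[C@H]1C(=C)CO[Si](C)(C)C(C)(C)C | intermediate
30 | (1S,2S,13S)-13-(triisopropylsilyloxy)cembra-3E,7Z,11E,15(17)-tetraene-2,16-diol | O[C@H]1/C=C(\C)CC/C=C(/C)CC/C=C(\C)[C@@H](O[Si](C(C)C)(C(C)C)C(C)C)C[C@H]1C(=C)CO | intermediate
31 | (1S,2S,13S)-2-hydroxy-13-(triisopropylsilyloxy)cembra-3E,7Z,11E,15(17)-tetraen-16-al (formed in the flask) | O[C@H]1/C=C(\C)CC/C=C(/C)CC/C=C(\C)[C@@H](O[Si](C(C)C)(C(C)C)C(C)C)C[C@H]1C(=C)C=O | intermediate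
32 | lactol of 31, 2,16-epoxy-16-ol, both C16 epimers (formed in the flask) | C=C1C(O)O[C@H]2/C=C(\C)CC/C=C(/C)CC/C=C(\C)[C@@H](O[Si](C(C)C)(C(C)C)C(C)C)C[C@@H]12 | intermediate
33 | (1S,2S,13S)-13-(triisopropylsilyloxy)cembra-3E,7Z,11E,15(17)-tetraen-16,2-olide | C=C1C(=O)O[C@H]2/C=C(\C)CC/C=C(/C)CC/C=C(\C)[C@@H](O[Si](C(C)C)(C(C)C)C(C)C)C[C@@H]12 | intermediate
34 | (1S,2S,13S)-13-hydroxycembra-3E,7Z,11E,15(17)-tetraen-16,2-olide | C=C1C(=O)O[C@H]2/C=C(\C)CC/C=C(/C)CC/C=C(\C)[C@@H](O)C[C@@H]12 | intermediate
35 | (1S,2S,11S,12S,13S)-11,12-epoxy-13-hydroxycembra-3E,7Z,15(17)-trien-16,2-olide | C=C1C(=O)O[C@H]2/C=C(\C)CC/C=C(/C)CC[C@@H]3O[C@@]3(C)[C@@H](O)C[C@@H]12 | intermediate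
36 | (1S,2S,3E,7Z,11S,12R,13R)-13-acetoxy-11,12-epoxycembra-3,7,15(17)-trien-16,2-olide, CNP0146076.3 | C=C1C(=O)O[C@H]2/C=C(\C)CC/C=C(/C)CC[C@@H]3O[C@@]3(C)[C@H](OC(C)=O)C[C@@H]12 | target

**Step count**

Total: 23 steps. Longest linear sequence: 21 steps (steps 1–5 and 8–23, nerol to target); steps 6–7 make acid 13.

**Steps most likely to fail**

1. Step 16 (ring contraction). The ring conformation imposed by the C13 silyloxy group may oppose the proton choice of the amide base, giving poor facial selectivity at C1/C2, and a [1,2]-shift may compete if the envelope is strained.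

2. Step 23 (Mitsunobu inversion). SN2 displacement at C13 is slowed by the adjacent fully substituted epoxide carbon, so the alkoxyphosphonium ion may eliminate or be acylated with retention. The fallback inverts C13 by oxidation and reagent-controlled reduction. It sets out from 35: Dess–Martin periodinane should give the C13 ketone, (1S,2S,11S,12R)-11,12-epoxy-13-oxocembra-3E,7Z,15(17)-trien-16,2-olide F1. Reduction with the (S)-B-methyl oxazaborolidine (CBS catalyst) and catecholborane in toluene at −78 °C, with the epoxide carbon as the large group, should give the 13R alcohol, (1S,2S,11S,12S,13R)-11,12-epoxy-13-hydroxycembra-3E,7Z,15(17)-trien-16,2-olide F2. Acetylation (Ac2O, DMAP, pyridine) brings the route back at 36.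

3. Step 22 (directed epoxidation). The macrocycle may hold the C13–C14 ring bond near the alkene plane, so that delivery of oxygen to the erythro face loses its preference. The fallback replaces conformational control by the substrate with reagent control. It sets out from 34 and uses Ti(OiPr)4, diisopropyl L-(+)-tartrate, t-BuOOH and 4 Å molecular sieves in CH2Cl2 at −20 °C (Sharpless conditions). For the 13S carbinol this tartrate is the matched, fast-reacting pairing and delivers oxygen to the same erythro face. The fallback comes back at 35 and makes no new compound (F0).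

Further compounds
F1 | step 23 | (1S,2S,11S,12R)-11,12-epoxy-13-oxocembra-3E,7Z,15(17)-trien-16,2-olide | C=C1C(=O)O[C@H]2/C=C(\C)CC/C=C(/C)CC[C@@H]3O[C@@]3(C)C(=O)C[C@@H]12
F2 | step 23 | (1S,2S,11S,12S,13R)-11,12-epoxy-13-hydroxycembra-3E,7Z,15(17)-trien-16,2-olide | C=C1C(=O)O[C@H]2/C=C(\C)CC/C=C(/C)CC[C@@H]3O[C@@]3(C)[C@H](O)C[C@@H]12
F0 | step 22 | none | none
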